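**Retrosynthetic overview** (flavone numbering: O1, C2, C3, C4, C4a, C5–C8, C8a)
1. Rings A and B are bought whole: ketone 1 carries ring A, acid 2 carries ring B. Ring C (the pyranone) is the only ring built, and it is closed last.
2. Key disconnection (C–O): the aryl O1–C8a bond, traced back to the one free ortho C–H of 1 and the carboxyl oxygen of 2 (delivered by the in-flask iodane 3), which gives aryl ester 4.
3. C–C disconnection: the C2–C3 bond, traced back to an O-to-C aroyl shift in 4 that gives diketone 5.
4. Final C–O disconnection: O1–C2, traced back to cyclodehydration of 5 through hemiketal 6 to flavone 7.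

Assumption: the target, 5,7,8-trimethoxy-2-(3,4,5-trimethoxyphenyl)-4H-chromen-4-one, is achiral, so there is no enantiomer to select and no stereocontrol is needed.

**Step 1**
Reactants: 1 1-(2,4,5-trimethoxyphenyl)ethan-1-one; 2 3,4,5-trimethoxybenzoic acid
Product: 4 2-acetyl-3,5,6-trimethoxyphenyl 3,4,5-trimethoxybenzoate, via bis(aroyloxy)iodobenzene 3 (not isolated)
Conditions: PhI(OAc)2 (1.5 equiv), 2 (3.3 equiv), PhCl, 50 °C, AcOH stripped in vacuo; then 1, Pd(O2CCF3)2 (10 mol %), ClCH2CH2Cl, 70 °C
Reagents that add atoms: PhI(OAc)2, CC(=O)OI(OC(C)=O)c1ccccc1 (its PhI unit is held in 3 only; no atom of it stays in 4)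
Why: Proposed new method: a ketone-directed, Pd-catalysed ortho C–H aroyloxylation in which the acetyl oxygen of 1 guides carboxylate-assisted palladation (concerted metalation–deprotonation) to the only free ortho C–H (C6; the other ortho carbon carries OMe), the five-membered palladacycle of divalent palladium is oxidised by the trivalent-iodine dicarboxylate 3 to an aryl aroate complex of tetravalent palladium, and C–O reductive elimination releases ester 4 and returns divalent palladium; the closest known reaction type is the ketone-directed Pd-catalysed ortho-hydroxylation of aryl ketones with PhI(O2CCF3)2 together with directed C–H acetoxylation by PhI(OAc)2, and what is new is the transfer of an aryl carboxylate taken from a free benzoic acid under weak ketone direction on a trialkoxyarene; no stereocentre is formed.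

**Step 2**
Reactants: 4 2-acetyl-3,5,6-trimethoxyphenyl 3,4,5-trimethoxybenzoate
Product: 5 1-(2-hydroxy-3,4,6-trimethoxyphenyl)-3-(3,4,5-trimethoxyphenyl)propane-1,3-dione
Conditions: KOtBu (3 equiv), THF, 0 °C to rt; then 1 M HCl
Reagents that add atoms: none
Why: Baker–Venkataraman rearrangement: the methyl ketone enolate adds to the neighbouring aryl ester carbonyl through a six-membered ring and collapses with O-to-C aroyl transfer, and formation of the doubly stabilised phenoxide–diketonate pulls the equilibrium over before HCl protonates it to 5; no stereocentre is formed.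

**Step 3**
Reactants: 5 1-(2-hydroxy-3,4,6-trimethoxyphenyl)-3-(3,4,5-trimethoxyphenyl)propane-1,3-dione
Product: 7 5,7,8-trimethoxy-2-(3,4,5-trimethoxyphenyl)-4H-chromen-4-one, via 2-hydroxyflavanone hemiketal 6 (not isolated)
Conditions: AcOH, conc. H2SO4 (cat.), 90 °C
Reagents that add atoms: none
Why: Acid-catalysed cyclodehydration (the closing stage of the classical Baker–Venkataraman flavone synthesis): the phenol adds to the protonated ring-B-side carbonyl to give hemiketal 6, whose single stereocentre forms as a racemate and is erased when water is lost to give the conjugated pyranone, while catalytic H2SO4 in AcOH leaves the six aryl methyl ethers untouched.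

**Compound list**
1 | 1-(2,4,5-trimethoxyphenyl)ethan-1-one (2',4',5'-trimethoxyacetophenone) | CC(=O)c1cc(OC)c(OC)cc1OC | starting material
2 | 3,4,5-trimethoxybenzoic acid | COc1cc(C(=O)O)cc(OC)c1OC | starting material
3 | [bis(3,4,5-trimethoxybenzoyloxy)iodo]benzene | COc1cc(C(=O)OI(OC(=O)c2cc(OC)c(OC)c(OC)c2)c2ccccc2)cc(OC)c1OC | intermediate
4 | 2-acetyl-3,5,6-trimethoxyphenyl 3,4,5-trimethoxybenzoate | CC(=O)c1c(OC)cc(OC)c(OC)c1OC(=O)c1cc(OC)c(OC)c(OC)c1 | intermediate
5 | 1-(2-hydroxy-3,4,6-trimethoxyphenyl)-3-(3,4,5-trimethoxyphenyl)propane-1,3-dione | COc1cc(OC)c(C(=O)CC(=O)c2cc(OC)c(OC)c(OC)c2)c(O)c1OC | intermediate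
6 | 2-hydroxy-5,7,8-trimethoxy-2-(3,4,5-trimethoxyphenyl)chroman-4-one (cyclic hemiketal, racemic, transient) | COc1cc(C2(O)CC(=O)c3c(OC)cc(OC)c(OC)c3O2)cc(OC)c1OC | intermediate
7 | 5,7,8-trimethoxy-2-(3,4,5-trimethoxyphenyl)-4H-chromen-4-one (bannamurpanisin) | COc1cc(-c2cc(=O)c3c(OC)cc(OC)c(OC)c3o2)cc(OC)c1OC | target

**Total step count:** 3
**Longest linear sequence:** 3 steps (1 → 4 → 5 → 7; acid 2 enters in step 1)

**Steps most likely to fail**

Step 1 (the proposed new step) is the main risk. The ketone is a weak directing group and the aroate is less electron-withdrawing than trifluoroacetate, so palladation may be slow. The trivalent-iodine oxidant may instead attack the electron-rich ring at the C–H between the two methoxy groups. Residual acetate may be transferred in place of the aroate. Pd(O2CCF3)2 is chosen so that a catalytic amount of trifluoroacetate keeps the metal electrophilic while the far more abundant aroate is the group transferred.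

The fallback uses known chemistry; it sets out from acid 2 and comes back at ester 4. Purchased 1,2,3,5-tetramethoxybenzene F1 is acetylated with AcCl/AlCl3 (CH2Cl2, 0 °C to rt). The first-formed 1-(2,3,4,6-tetramethoxyphenyl)ethan-1-one F2 loses, in the same pot, the methyl of the methoxy group squeezed between the acetyl group and a neighbouring methoxy group. This gives 1-(2-hydroxy-3,4,6-trimethoxyphenyl)ethan-1-one F3; the site of demethylation is recalled from the classical preparation and should be confirmed on the first batch. Steglich esterification of F3 with acid 2 (DCC, DMAP, CH2Cl2) gives 4. Here the aryl C–O bond is bought in rather than made by C–H activation.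

Step 2 may fail if the base cleaves the hindered aryl ester instead of triggering the acyl shift. The fallback sets out from ester 4 and comes back at flavone 7, replacing the enolate acyl transfer by an intramolecular Wittig olefination of the ester carbonyl. The acetyl group of 4 is brominated at the α-carbon (CuBr2, EtOAc/CHCl3, reflux) to 2-(2-bromoacetyl)-3,5,6-trimethoxyphenyl 3,4,5-trimethoxybenzoate F4. PPh3 in toluene then gives {2-oxo-2-[3,4,6-trimethoxy-2-(3,4,5-trimethoxybenzoyloxy)phenyl]ethyl}triphenylphosphonium bromide F5. K2CO3 in refluxing toluene gives the acyl-stabilised ylide 3,5,6-trimethoxy-2-[2-(triphenyl-λ5-phosphanylidene)acetyl]phenyl 3,4,5-trimethoxybenzoate F6, which closes ring C by forming the C2=C3 bond directly, with no diketone and no acid step.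

Step 3 is the safest step; its risk is acid-induced loss of the C5 methyl ether or incomplete ring closure. The fallback sets out from ester 4 and comes back at flavone 7 by an acid-free oxidative ring closure. Ester 4 is stirred with KOH in aqueous EtOH together with purchased 3,4,5-trimethoxybenzaldehyde F7. The base first cleaves the aryl ester, giving 1-(2-hydroxy-3,4,6-trimethoxyphenyl)ethan-1-one F3 (the compound already met in the fallback to step 1) and returning acid 2. F3 then undergoes Claisen–Schmidt condensation in the same pot to (E)-1-(2-hydroxy-3,4,6-trimethoxyphenyl)-3-(3,4,5-trimethoxyphenyl)prop-2-en-1-one F8. I2 (cat.) in DMSO at 120 °C then closes ring C by oxa-Michael addition and dehydrogenates it to 7.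

**Further compounds**
F1 | step 1 | 1,2,3,5-tetramethoxybenzene | COc1cc(OC)c(OC)c(OC)c1
F2 | step 1 | 1-(2,3,4,6-tetramethoxyphenyl)ethan-1-one | CC(=O)c1c(OC)cc(OC)c(OC)c1OC
F3 | step 1 | 1-(2-hydroxy-3,4,6-trimethoxyphenyl)ethan-1-one | CC(=O)c1c(OC)cc(OC)c(OC)c1O
F4 | step 2 | 2-(2-bromoacetyl)-3,5,6-trimethoxyphenyl 3,4,5-trimethoxybenzoate | O=C(CBr)c1c(OC)cc(OC)c(OC)c1OC(=O)c1cc(OC)c(OC)c(OC)c1
F5 | step 2 | {2-oxo-2-[3,4,6-trimethoxy-2-(3,4,5-trimethoxybenzoyloxy)phenyl]ethyl}triphenylphosphonium bromide | [Br-].O=C(C[P+](c1ccccc1)(c1ccccc1)c1ccccc1)c1c(OC)cc(OC)c(OC)c1OC(=O)c1cc(OC)c(OC)c(OC)c1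
F6 | step 2 | 3,5,6-trimethoxy-2-[2-(triphenyl-λ5-phosphanylidene)acetyl]phenyl 3,4,5-trimethoxybenzoate | O=C(C=P(c1ccccc1)(c1ccccc1)c1ccccc1)c1c(OC)cc(OC)c(OC)c1OC(=O)c1cc(OC)c(OC)c(OC)c1
F7 | step 3 | 3,4,5-trimethoxybenzaldehyde | COc1cc(C=O)cc(OC)c1OC
F8 | step 3 | (E)-1-(2-hydroxy-3,4,6-trimethoxyphenyl)-3-(3,4,5-trimethoxyphenyl)prop-2-en-1-one | COc1cc(OC)c(C(=O)/C=C/c2cc(OC)c(OC)c(OC)c2)c(O)c1OC
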